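## Analysis of the target

- The target is a 3,4-dihydroisocoumarin lactol. In isochroman-1-one numbering it has the lactone carbonyl C1, ring oxygen O2, hemiketal carbon C3 and methine C4, fused to a pentasubstituted benzene ring A (C5 methyl, C6 methoxy, C7 hydrogen, C8 hydroxyl).
- C3 carries a hydroxyl group and the C9 methylene. The C9 oxygen is acylated by ring B, 2,4-dihydroxy-5,6-dimethylbenzoic acid, whose carboxyl sits on C1′.
- There are two adjacent stereocentres, C4 (S) and C3 (R). The C4 methyl and the C3 hydroxyl lie on opposite faces of the lactone ring, and C9 is cis to the C4 methyl.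
- C3 is a hemiketal and equilibrates through the open keto acid. Only C4 therefore has to be set by a reagent; C3 follows from C4 under thermodynamic control.
- In the open form C4 is benzylic and α to the C3 ketone, so it is lost to any base. The lactol can also lose water to an isocoumarin under acid, and both rings carry oxidisable free phenols.
- Ring A is crowded, with C4a meta to both oxygens. The aroyl carbon of ring B is flanked by a hydroxyl and a methyl group, so a conventional esterification at C9 is unattractive.
- The strategy rests on ring B being a tetraketide resorcylate (hydroxyls on C2′ and C4′, methyls on C5′ and C6′). Its ester C–O bond and its C1′–C6′ ring bond can both be formed from an open-chain polyketone built on the C9 oxygen.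

## Retrosynthetic reasoning

**Lactol opening (25 to 24 to 23).** The O2–C3 bond of 25 is opened to the keto acid 24. The C1 acid and the C8 phenol are then masked as the benzyl ester and benzyl ether of 23. Both benzyl groups fall to hydrogenolysis under neutral conditions, the only conditions under which a C3 ketone next to C4 is safe. The forward step has to free the acid and let it add to the ketone; the C3 configuration then settles by equilibration.

**Ketone masked as alkene (23 to 21).** The C3 ketone is traced back through diol 22 to the methylidene group of 21. With C3 as an alkene carbon there is no carbonyl next to C4, so base can be used earlier in the route. The forward reaction has to cleave the only C=C bond of the molecule.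

**Key disconnection (21 to 13 and 17).** The C9–O–acyl bond and the C1′–C6′ bond of ring B are cut together. This leads through the cyclic aldol 20 and the triketo ester 19 to the acylketene 18, and so to alcohol 13 and dioxinone 17. Cutting here turns a hindered acylation into the addition of a primary alcohol to a ketene and delivers ring B with free phenols. The forward reaction must generate 18 from 17 by heat, capture it with the single hydroxyl of 13, and then close and aromatise ring B.

**Dioxinone partner (17 to 16 to 14 and 15).** Two C–C bonds of the side chain of 17 are cut in turn, both made forwards by Claisen-type acylations. The first joins 14 and 15 to give 16; the second adds the terminal acetyl group at the CH2 of the ethyl ketone.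

**Ring A functional groups (13 back to 7).** The C9 alcohol of 13 comes from the methyl ester of 12. The two benzyl groups of 12 come from the hydroxy acid 11, and the C8 hydroxyl of 11 from the methoxy group of 10. The carboxyl of 10 comes from the aldehyde 9, and the C8a–carbon bond of 9 from electrophilic formylation of 7 through iminium salt 8.
- The C8a carbon is added only after the stereocentre exists, because C8a is the ring position para to the C6 methoxy group and can be reached by electrophilic substitution.
- The carboxyl, once present, singles out the C8 oxygen for demethylation by chelation.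
- The ester is kept to the end of this sequence because a free allylic alcohol would not survive the formylation conditions.

**Stereocentre (7 to 6).** The C4–methyl bond is cut. Forwards, an enantioselective SN2′ methylation of the allylic bromide 6 sets C4. It also produces the C3 methylidene group and C9 at the ester oxidation level in the same step. At this stage the benzylic carbon has only one ortho substituent.

**Allylic bromide (6 to 5 to 3 and 4).** The bromide 6 arises by allylic transposition from carbinol 5. The C4–C3 bond of 5 is made by a Morita–Baylis–Hillman reaction of aldehyde 3 with 4.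

**Aldehyde (3 to 2 to 1).** The C5 methyl of 3 is introduced by cross-coupling at the bromide of 2. That bromide is placed by bromination of 1 at the carbon next to the formyl group.

## Alternatives that were turned down

**Alternative 1:** ring A built last by a biomimetic aldol.
- Disconnection: the C8a–C4a bond of ring A. The precursor is the open-chain dioxinone polyketone A1, in which the dioxinone supplies C1, C8a and C8 and the C4–C3–C9 unit (C3 as a silyl ether, ring B already attached as its dibenzyl ether) hangs from the C4a ketone.
- Forward key step: Et3N brings the dioxinone α-carbon onto the C4a ketone, and mild acid dehydrates to the benzodioxinone A2, in which only the C6 hydroxyl is free.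
- For: the ring A oxygens come out differentiated, with C1 and the C8 oxygen tied in the acetonide and C6–OH ready for methylation. No electrophilic substitution or demethylation is needed. On this point the alternative is stronger than the chosen route.
- Against: in A1 the C4 stereocentre sits α to the C4a ketone of a polycarbonyl chain, both while A1 is assembled by acylation and during the amine treatment, so it can enolise. A second stereocentre at C3 must be made and later destroyed by oxidation. Ring B has to be prepared separately in protected form and joined by conventional acylation of a hindered acid. The acetonide must finally be opened by a nucleophile at a stage close to the C3 ketone.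
- Comparison: more steps and a stereocentre at risk in the key step itself. The chosen route gives up the differentiated oxygens but keeps C4 away from any carbonyl until two neutral final steps, and obtains the ring B ester without acylation.

**Alternative 2:** ring expansion of an indanone α-ketol.
- Disconnection: C1–O2 and O2–C3 of the lactol, traced to the indanone A3 in which C1 and C3 are directly bonded.
- Forward key step: H5IO6 cleaves the C1–C3 bond of the tertiary α-ketol, and the new carboxyl adds to the freed C3 ketone to give the tribenzyl lactol A4.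
- For: the end-game is short and never basic, and all phenols are benzylated when periodate is present. This is stronger than the chosen route, whose cleavage step meets the free ring B phenols. In A3 the C4 carbon is not α to the ketone.
- Against: a five-membered ring must be made only to be broken. C4 still needs an enantioselective step on the indanone. Indanone C2 has to receive both a hydroxyl and an oxygenated methylene by enolate chemistry; an acyloxymethyl group already in place would be eliminated from that enolate, so ring B must be attached afterwards by acylating a neopentyl-type alcohol with the hindered acid next to a rearrangement-prone α-ketol.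
- Comparison: the chosen route has no sacrificial ring and forms the ester thermally under neutral conditions. In exchange it accepts the less protected cleavage step.

**Alternative 3:** Diels–Alder benzannulation of ring A.
- Disconnection: C5–C4a and C8–C8a. The diene A5 adds to the chiral ynoate A6, and loss of methanol aromatises the adduct to the benzoate A7.
- For: the polarity of diene and ynoate fixes the regiochemistry. C6–OMe, free C8–OH and the C1 carboxylate arrive in one convergent step. This again beats the chosen route in functional-group economy on ring A.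
- Against: the C5–C4a bond must form between a methyl-bearing diene terminus and an alkyne carbon that carries the branched C4 substituent, giving three contiguous ring substituents. This calls for prolonged heating, under which the ketene-acetal diene is labile and the propargylic C4–H of A6 can isomerise towards an allene. C3 again needs a disposable stereocentre and a late oxidation beside a free C8 phenol. Ring B is carried as a protected, conventionally acylated unit, and the tert-butyl ester needs acid at the end.
- Comparison: the chosen route prepares ring A stepwise and is longer there, but each operation is standard. Its risk sits in one step that also makes ring B and its ester.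

Key step: step 13

**Assumptions**
- The sense of induction of Taniaphos on a 2-alkoxycarbonyl allylic bromide is not predictable with confidence; the ligand antipode that gives the (S) centre is fixed in a first run (both antipodes are available).
- The (3R) hemiketal, with axial hydroxyl anti to the pseudo-axial C4 methyl, is taken to be the thermodynamically preferred C3 epimer.

## Route

Step 1
Reactants: 1 3,5-dimethoxybenzaldehyde
Product: 2 2-bromo-3,5-dimethoxybenzaldehyde
Conditions: NBS (1.05 equiv), MeCN, 0 °C to rt
Reagents that add atoms: N-bromosuccinimide, O=C1CCC(=O)N1Br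
Why: Electrophilic aromatic bromination; the carbon next to the formyl group is para to one methoxy group and ortho to the other, whereas the carbon between the two methoxy groups is more crowded, so one equivalent of NBS should give the 2-bromo aldehyde.

Step 2
Reactants: 2 2-bromo-3,5-dimethoxybenzaldehyde
Product: 3 3,5-dimethoxy-2-methylbenzaldehyde
Conditions: MeB(OH)2, PdCl2(dppf) (3 mol %), K2CO3, dioxane–H2O, 90 °C
Reagents that add atoms: methylboronic acid, CB(O)O
Why: Suzuki–Miyaura cross-coupling of an aryl bromide with methylboronic acid; the ortho formyl group is tolerated and a methyl group has no β-hydrogen to lose.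

Step 3
Reactants: 3 3,5-dimethoxy-2-methylbenzaldehyde; 4 methyl acrylate
Product: 5 methyl 2-[(3,5-dimethoxy-2-methylphenyl)(hydroxy)methyl]prop-2-enoate (racemic)
Conditions: DABCO (1 equiv), MeOH, rt, several days
Reagents that add atoms: none
Why: Morita–Baylis–Hillman reaction: DABCO adds to 4 and the ammonium enolate adds to the aldehyde of 3, forming the future C4–C3 bond; the reaction is slow for an ortho-substituted aldehyde but the methoxy groups are meta to the formyl group and do not deactivate it by resonance, and the carbinol centre may be racemic because step 4 erases it.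

Step 4
Reactants: 5 methyl 2-[(3,5-dimethoxy-2-methylphenyl)(hydroxy)methyl]prop-2-enoate
Product: 6 methyl (2Z)-2-(bromomethyl)-3-(3,5-dimethoxy-2-methylphenyl)prop-2-enoate
Conditions: PBr3 (0.5 equiv), Et2O, 0 °C to rt
Reagents that add atoms: phosphorus tribromide, BrP(Br)Br
Why: Bromination of a Baylis–Hillman alcohol with allylic transposition; the conjugated trisubstituted (Z)-bromide with the aryl group trans to the ester is the thermodynamic product and places the leaving group on the future C3 methylidene carbon.

Step 5
Reactants: 6 methyl (2Z)-2-(bromomethyl)-3-(3,5-dimethoxy-2-methylphenyl)prop-2-enoate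
Product: 7 methyl (3S)-3-(3,5-dimethoxy-2-methylphenyl)-2-methylidenebutanoate
Conditions: MeMgBr (1.2 equiv, slow addition), CuBr·SMe2 (5 mol %), Taniaphos [1-(α-dimethylamino-2-diphenylphosphinobenzyl)-2-diphenylphosphinoferrocene] (6 mol %), CH2Cl2, −78 °C
Reagents that add atoms: methylmagnesium bromide, C[Mg]Br
Why: Copper-catalysed asymmetric allylic alkylation (SN2′): the chiral methylcopper species adds to the benzylic alkene carbon and bromide leaves from the CH2 group, a regiochemistry that the acrylate polarity reinforces; the ferrocenyl diphosphine on copper selects the enantiotopic face of the C4=C3 double bond and so sets C4 as (S), while the benzylic carbon has only one ortho neighbour.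

Step 6
Reactants: 7 methyl (3S)-3-(3,5-dimethoxy-2-methylphenyl)-2-methylidenebutanoate
Product: 9 methyl (3S)-3-(2-formyl-3,5-dimethoxy-6-methylphenyl)-2-methylidenebutanoate, via aryl iminium chloride 8 (not isolated)
Conditions: POCl3, DMF, 0 to 70 °C; then aq. NaOAc
Reagents that add atoms: N,N-dimethylformamide, CN(C)C=O; water, O
Why: Vilsmeier–Haack formylation; C8a is para to the C6 methoxy group and ortho to the C8 methoxy group, while C7 lies between two methoxy groups (one pushed towards it by the C5 methyl) and should be avoided by the bulky chloroiminium ion; the electron-poor acrylate does not react and C4 is not touched under acidic conditions.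

Step 7
Reactants: 9 methyl (3S)-3-(2-formyl-3,5-dimethoxy-6-methylphenyl)-2-methylidenebutanoate
Product: 10 2,4-dimethoxy-5-methyl-6-[(2S)-4-methoxy-3-methylidene-4-oxobutan-2-yl]benzoic acid
Conditions: NaClO2, NaH2PO4, 2-methylbut-2-ene, t-BuOH–H2O, 0 °C to rt
Reagents that add atoms: sodium chlorite, [Na+].[O-]Cl=O
Why: Pinnick oxidation of the aldehyde to the acid at buffered pH; 2-methylbut-2-ene removes HOCl so that neither the arene C7–H nor the alkene is chlorinated.

Step 8
Reactants: 10 2,4-dimethoxy-5-methyl-6-[(2S)-4-methoxy-3-methylidene-4-oxobutan-2-yl]benzoic acid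
Product: 11 2-hydroxy-4-methoxy-5-methyl-6-[(2S)-4-methoxy-3-methylidene-4-oxobutan-2-yl]benzoic acid
Conditions: BCl3 (2.5 equiv), CH2Cl2, −78 to 0 °C; then H2O
Reagents that add atoms: none
Why: Chelation-controlled ether cleavage: boron binds the carboxyl group and the neighbouring C8 methoxy oxygen in a six-membered chelate and chloride removes only that methyl group; the C6 methoxy group, para to the carboxyl, and the methyl ester should survive at low temperature.

Step 9
Reactants: 11 2-hydroxy-4-methoxy-5-methyl-6-[(2S)-4-methoxy-3-methylidene-4-oxobutan-2-yl]benzoic acid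
Product: 12 benzyl 2-(benzyloxy)-4-methoxy-5-methyl-6-[(2S)-4-methoxy-3-methylidene-4-oxobutan-2-yl]benzoate
Conditions: BnBr (2.4 equiv), K2CO3, DMF, rt to 40 °C
Reagents that add atoms: benzyl bromide, BrCc1ccccc1
Why: O-Alkylation of the carboxylate and the phenoxide with benzyl bromide (Williamson type); the hindered acid is esterified at oxygen and not at the acyl carbon, and carbonate at this temperature is too weak to remove the C4 hydrogen or to move the double bond.

Step 10
Reactants: 12 benzyl 2-(benzyloxy)-4-methoxy-5-methyl-6-[(2S)-4-methoxy-3-methylidene-4-oxobutan-2-yl]benzoate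
Product: 13 benzyl 2-(benzyloxy)-6-[(2S)-4-hydroxy-3-methylidenebutan-2-yl]-4-methoxy-5-methylbenzoate
Conditions: iBu2AlH (2.2 equiv), CH2Cl2, −78 °C; then aq. potassium sodium tartrate
Reagents that add atoms: none
Why: 1,2-Reduction of the conjugated methyl ester by iBu2AlH to the allylic alcohol; the benzyl benzoate is flanked by two ortho substituents and should react much more slowly at −78 °C with a controlled amount of hydride.

Step 11
Reactants: 14 2,2,6-trimethyl-4H-1,3-dioxin-4-one; 15 propionyl chloride
Product: 16 2,2-dimethyl-6-(2-oxobutyl)-4H-1,3-dioxin-4-one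
Conditions: LiN(SiMe3)2 (2 equiv), 14 (2 equiv), THF, −78 °C; then 15 (1 equiv); aq. NH4Cl
Reagents that add atoms: none
Why: Vinylogous Claisen acylation: the lithium dienolate of 14 is acylated by 15 at the exocyclic carbon; the second equivalent of dienolate deprotonates the more acidic product and is recovered as 14.

Step 12
Reactants: 16 2,2-dimethyl-6-(2-oxobutyl)-4H-1,3-dioxin-4-one
Product: 17 2,2-dimethyl-6-(3-methyl-2,4-dioxopentyl)-4H-1,3-dioxin-4-one
Conditions: LiN(iPr)2 (2.2 equiv), THF, −78 °C; then MeC(O)N(OMe)Me, −78 to −30 °C; then 1 M HCl
Reagents that add atoms: N-methoxy-N-methylacetamide, CC(=O)N(C)OC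
Why: Claisen acylation of a dianion: the second deprotonation of 16 occurs at the CH2 of the ethyl ketone and this more reactive carbon attacks the N-methoxy-N-methyl amide, whose chelated tetrahedral adduct collapses only on acidic work-up, so that neither double acylation nor proton transfer from the product occurs.

Step 13
Reactants: 13 benzyl 2-(benzyloxy)-6-[(2S)-4-hydroxy-3-methylidenebutan-2-yl]-4-methoxy-5-methylbenzoate; 17 2,2-dimethyl-6-(3-methyl-2,4-dioxopentyl)-4H-1,3-dioxin-4-one
Product: 21 benzyl 2-(benzyloxy)-6-{(2S)-4-[(2,4-dihydroxy-5,6-dimethylbenzoyl)oxy]-3-methylidenebutan-2-yl}-4-methoxy-5-methylbenzoate, via acylketene 18 (not isolated), via triketo ester 19 (not isolated), via cyclic aldol 20 (not isolated)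
Conditions: 17 (1.5 equiv), PhMe, 110 °C; then Cs2CO3, iPrOH–CH2Cl2, rt; then 1 M HCl
Reagents that add atoms: none
Why: On heating, 17 undergoes a retro-[4+2] cycloreversion that expels acetone and gives acylketene 18, to which the primary allylic hydroxyl of 13 adds to give triketo ester 19, so the ester C–O bond is made at a ketene carbon and not at a hindered aroyl carbon. Cs2CO3 then forms the stabilised carbanion at C1′ (between the ester and the C2′ ketone), which attacks the terminal methyl ketone (future C6′) in a 6-(enolendo)-exo-trig aldol closure to 20; acidification dehydrates 20 and the two remaining ring ketones enolise, so ring B appears as the free resorcinol of 21. The closest known reaction type is the thermolysis of diketo-dioxinones in the presence of an alcohol followed by base-induced aromatisation to resorcylate esters; the departures are the methyl group between the two terminal ketones and the size of the alcohol. No lasting stereocentre is formed, since the carbinol and methine centres of 20 vanish on aromatisation, and C4 is safe because C3 is an alkene carbon and offers no enolisable carbonyl. The step needs chemoselective capture, which is secured because 13 has a single free hydroxyl, the phenol and the acid being benzylated. It also needs the carbocyclic aldol to win over attack of an enol oxygen on the ester (a pyranone, with loss of 13), over Claisen closure from the methyl-bearing carbon, and over aldol attack from the terminal methyl; the mild carbonate in an alcohol medium, the much higher acidity of the C1′ hydrogens, and the fact that Claisen closure would give a quaternary carbon that cannot aromatise all favour the desired mode. The cheap partner 17 is used in excess so that self-cyclisation of 18 does not consume 13.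

Step 14
Reactants: 21 benzyl 2-(benzyloxy)-6-{(2S)-4-[(2,4-dihydroxy-5,6-dimethylbenzoyl)oxy]-3-methylidenebutan-2-yl}-4-methoxy-5-methylbenzoate
Product: 23 benzyl 2-(benzyloxy)-6-{(2S)-4-[(2,4-dihydroxy-5,6-dimethylbenzoyl)oxy]-3-oxobutan-2-yl}-4-methoxy-5-methylbenzoate, via vicinal diol 22 (not isolated)
Conditions: OsO4 (2 mol %), NaIO4 (4 equiv), 2,6-lutidine, dioxane–H2O, rt
Reagents that add atoms: osmium tetroxide, O=[Os](=O)(=O)=O; sodium periodate, [Na+].[O-]I(=O)(=O)=O
Why: Lemieux–Johnson oxidative cleavage: OsO4 dihydroxylates the only alkene to diol 22 and periodate cleaves it to the C3 ketone and formaldehyde while reoxidising osmium; 2,6-lutidine keeps the medium near neutral so that C4, now benzylic and α to a ketone, is not enolised.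

Step 15
Reactants: 23 benzyl 2-(benzyloxy)-6-{(2S)-4-[(2,4-dihydroxy-5,6-dimethylbenzoyl)oxy]-3-oxobutan-2-yl}-4-methoxy-5-methylbenzoate
Product: 25 [(3R,4S)-3,8-dihydroxy-6-methoxy-4,5-dimethyl-1-oxo-3,4-dihydro-1H-isochromen-3-yl]methyl 2,4-dihydroxy-5,6-dimethylbenzoate, via open keto acid 24 (not isolated)
Conditions: H2 (1 atm), Pd on carbon, EtOAc, rt
Reagents that add atoms: none
Why: Hydrogenolysis of the benzyl ester and the benzyl aryl ether under neutral conditions gives keto acid 24, whose carboxyl oxygen adds to the C3 ketone (ring–chain tautomerism, 6-exo-trig) to close the lactol; C3 is set under thermodynamic control by C4, the hydroxyl taking the axial position (anomeric effect, larger C9 group equatorial) anti to the C4 methyl, which the peri C5 methyl forces pseudo-axial, and this is the (3R) epimer.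

## Compound list

1 | 3,5-dimethoxybenzaldehyde | COc1cc(C=O)cc(OC)c1 | starting material
2 | 2-bromo-3,5-dimethoxybenzaldehyde | COc1cc(OC)c(Br)c(C=O)c1 | intermediate
3 | 3,5-dimethoxy-2-methylbenzaldehyde | COc1cc(OC)c(C)c(C=O)c1 | intermediate
4 | methyl acrylate | C=CC(=O)OC | starting material
5 | methyl 2-[(3,5-dimethoxy-2-methylphenyl)(hydroxy)methyl]prop-2-enoate (racemic) | COC(=O)C(=C)C(O)c1cc(OC)cc(OC)c1C | intermediate
6 | methyl (2Z)-2-(bromomethyl)-3-(3,5-dimethoxy-2-methylphenyl)prop-2-enoate | BrC/C(=C\c1cc(OC)cc(OC)c1C)C(=O)OC | intermediate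
7 | methyl (3S)-3-(3,5-dimethoxy-2-methylphenyl)-2-methylidenebutanoate | COc1cc(OC)cc(c1C)[C@H](C)C(=C)C(=O)OC | intermediate
8 | {2,4-dimethoxy-5-methyl-6-[(2S)-4-methoxy-3-methylidene-4-oxobutan-2-yl]phenyl}methylidene(dimethyl)iminium chloride | COc1cc(OC)c(C=[N+](C)C)c(c1C)[C@H](C)C(=C)C(=O)OC.[Cl-] | intermediate (not isolated)
9 | methyl (3S)-3-(2-formyl-3,5-dimethoxy-6-methylphenyl)-2-methylidenebutanoate | COc1cc(OC)c(C=O)c(c1C)[C@H](C)C(=C)C(=O)OC | intermediate
10 | 2,4-dimethoxy-5-methyl-6-[(2S)-4-methoxy-3-methylidene-4-oxobutan-2-yl]benzoic acid | COc1cc(OC)c(C(=O)O)c(c1C)[C@H](C)C(=C)C(=O)OC | intermediate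
11 | 2-hydroxy-4-methoxy-5-methyl-6-[(2S)-4-methoxy-3-methylidene-4-oxobutan-2-yl]benzoic acid | COc1cc(O)c(C(=O)O)c(c1C)[C@H](C)C(=C)C(=O)OC | intermediate
12 | benzyl 2-(benzyloxy)-4-methoxy-5-methyl-6-[(2S)-4-methoxy-3-methylidene-4-oxobutan-2-yl]benzoate | COc1cc(OCc2ccccc2)c(C(=O)OCc2ccccc2)c(c1C)[C@H](C)C(=C)C(=O)OC | intermediate
13 | benzyl 2-(benzyloxy)-6-[(2S)-4-hydroxy-3-methylidenebutan-2-yl]-4-methoxy-5-methylbenzoate | COc1cc(OCc2ccccc2)c(C(=O)OCc2ccccc2)c(c1C)[C@H](C)C(=C)CO | intermediate
14 | 2,2,6-trimethyl-4H-1,3-dioxin-4-one | CC1=CC(=O)OC(C)(C)O1 | starting material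
15 | propionyl chloride | CCC(=O)Cl | starting material
16 | 2,2-dimethyl-6-(2-oxobutyl)-4H-1,3-dioxin-4-one | CCC(=O)CC1=CC(=O)OC(C)(C)O1 | intermediate
17 | 2,2-dimethyl-6-(3-methyl-2,4-dioxopentyl)-4H-1,3-dioxin-4-one | CC(=O)C(C)C(=O)CC1=CC(=O)OC(C)(C)O1 | intermediate
18 | 6-methyloct-1-ene-1,3,5,7-tetrone (acylketene) | CC(=O)C(C)C(=O)CC(=O)C=C=O | intermediate (not isolated)
19 | benzyl 2-(benzyloxy)-4-methoxy-5-methyl-6-{(2S)-3-methylidene-4-[(6-methyl-3,5,7-trioxooctanoyl)oxy]butan-2-yl}benzoate | COc1cc(OCc2ccccc2)c(C(=O)OCc2ccccc2)c(c1C)[C@H](C)C(=C)COC(=O)CC(=O)CC(=O)C(C)C(C)=O | intermediate (not isolated)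
20 | benzyl 2-(benzyloxy)-6-{(2S)-4-[(2-hydroxy-2,3-dimethyl-4,6-dioxocyclohexane-1-carbonyl)oxy]-3-methylidenebutan-2-yl}-4-methoxy-5-methylbenzoate (carbocycle centres undefined) | COc1cc(OCc2ccccc2)c(C(=O)OCc2ccccc2)c(c1C)[C@H](C)C(=C)COC(=O)C1C(=O)CC(=O)C(C)C1(C)O | intermediate (not isolated)
21 | benzyl 2-(benzyloxy)-6-{(2S)-4-[(2,4-dihydroxy-5,6-dimethylbenzoyl)oxy]-3-methylidenebutan-2-yl}-4-methoxy-5-methylbenzoate | COc1cc(OCc2ccccc2)c(C(=O)OCc2ccccc2)c(c1C)[C@H](C)C(=C)COC(=O)c1c(O)cc(O)c(C)c1C | intermediate
22 | benzyl 2-(benzyloxy)-6-{(2S)-4-[(2,4-dihydroxy-5,6-dimethylbenzoyl)oxy]-3-hydroxy-3-(hydroxymethyl)butan-2-yl}-4-methoxy-5-methylbenzoate (C3 epimers) | COc1cc(OCc2ccccc2)c(C(=O)OCc2ccccc2)c(c1C)[C@H](C)C(O)(CO)COC(=O)c1c(O)cc(O)c(C)c1C | intermediate (not isolated)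
23 | benzyl 2-(benzyloxy)-6-{(2S)-4-[(2,4-dihydroxy-5,6-dimethylbenzoyl)oxy]-3-oxobutan-2-yl}-4-methoxy-5-methylbenzoate | COc1cc(OCc2ccccc2)c(C(=O)OCc2ccccc2)c(c1C)[C@H](C)C(=O)COC(=O)c1c(O)cc(O)c(C)c1C | intermediate
24 | 2-hydroxy-4-methoxy-5-methyl-6-{(2S)-4-[(2,4-dihydroxy-5,6-dimethylbenzoyl)oxy]-3-oxobutan-2-yl}benzoic acid | COc1cc(O)c(C(=O)O)c(c1C)[C@H](C)C(=O)COC(=O)c1c(O)cc(O)c(C)c1C | intermediate (not isolated)
25 | [(3R,4S)-3,8-dihydroxy-6-methoxy-4,5-dimethyl-1-oxo-3,4-dihydro-1H-isochromen-3-yl]methyl 2,4-dihydroxy-5,6-dimethylbenzoate | COc1cc(O)c2c(c1C)[C@H](C)[C@](O)(COC(=O)c1c(O)cc(O)c(C)c1C)OC2=O | target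

## Step count and least certain steps

Total step count: 15. Longest linear sequence: 13 steps (steps 1 to 10, then 13 to 15); the dioxinone branch (steps 11 and 12) joins at step 13.

**Step 13 (key step).** The acylketene 18 may close on its own enol to a hydroxypyranone before the alcohol adds. On adding base, the triketo ester 19 may expel the alcohol by pyranone or Claisen closure instead of undergoing the aldol. Dehydration of 20 may also stall. The fallback sets out from 13 and 17 and returns at 21. Compound 17 is thermolysed with benzyl alcohol and aromatised with Cs2CO3 and acid to benzyl 2,4-dihydroxy-5,6-dimethylbenzoate F1. Hydrogenolysis over Pd on carbon then gives 2,4-dihydroxy-5,6-dimethylbenzoic acid F2. In parallel, 13 is converted with CBr4 and PPh3 into benzyl 2-(benzyloxy)-6-[(2S)-4-bromo-3-methylidenebutan-2-yl]-4-methoxy-5-methylbenzoate F3. With KHCO3 in DMF only the carboxyl of F2 is ionised, and its oxygen displaces the primary allylic bromide of F3 to give 21. The ester is then formed by carboxylate alkylation, again without attack on the hindered aroyl carbon.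

**Step 5.** Facial selectivity may be poor, or an uncatalysed Grignard addition–elimination may erode the enantiomeric purity. Direct SN2 displacement at the CH2Br group and 1,2-addition to the ester are lesser risks. The fallback sets out from 3 and returns at 7.
- Doebner–Knoevenagel condensation with malonic acid gives (2E)-3-(3,5-dimethoxy-2-methylphenyl)prop-2-enoic acid F4.
- Its pivaloyl mixed anhydride acylates lithiated (R)-4-phenyloxazolidin-2-one to give (4R)-3-[(2E)-3-(3,5-dimethoxy-2-methylphenyl)prop-2-enoyl]-4-phenyl-1,3-oxazolidin-2-one F5.
- MeMgBr with CuBr·SMe2 adds to the chelated syn-s-cis enoyl conformer anti to the phenyl group, giving (4R)-3-[(3R)-3-(3,5-dimethoxy-2-methylphenyl)butanoyl]-4-phenyl-1,3-oxazolidin-2-one F6.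
- NaOMe in MeOH releases methyl (3R)-3-(3,5-dimethoxy-2-methylphenyl)butanoate F7.
- The lithium enolate of F7 reacts with dimethylmethyleneiminium iodide to give methyl (3R)-3-(3,5-dimethoxy-2-methylphenyl)-2-[(dimethylamino)methyl]butanoate F8.
- Quaternisation with MeI and elimination with DBU give 7. The descriptor changes from (3R) to (3S) only because the new methylidene carbon outranks the aryl group; the centre itself is not touched.

**Step 6.** Substitution at C7 instead of C8a, or a stalled reaction beside the branched side chain. The fallback sets out from 7 and returns at 10. NBS in MeCN, a smaller electrophile that strongly prefers the position para to a methoxy group, gives methyl (3R)-3-(2-bromo-3,5-dimethoxy-6-methylphenyl)-2-methylidenebutanoate F9 (descriptor changed by the bromine only). Hydroxycarbonylation of F9 with Pd(OAc)2, Xantphos, CO, H2O and Et3N in dioxane then gives the acid 10.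

**Step 14.** The free resorcinol ring B may be oxidised by periodate, and C4 may epimerise once the ketone is present. The fallback sets out from 21 and returns at 25.
- The two phenols of 21 are benzylated (BnBr, Cs2CO3, DMF, harmless while C3 is still an alkene carbon) to give benzyl 2-(benzyloxy)-6-{(2S)-4-[(2,4-bis(benzyloxy)-5,6-dimethylbenzoyl)oxy]-3-methylidenebutan-2-yl}-4-methoxy-5-methylbenzoate F10.
- The same OsO4/NaIO4 cleavage gives benzyl 2-(benzyloxy)-6-{(2S)-4-[(2,4-bis(benzyloxy)-5,6-dimethylbenzoyl)oxy]-3-oxobutan-2-yl}-4-methoxy-5-methylbenzoate F11.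
- Hydrogenolysis of all four benzyl groups leads through 24 to 25.

**Step 10.** Hydride may also attack the benzyl ester, or the new aluminium alkoxide may transesterify onto it. The fallback sets out from 11 and returns at 13. The methyl ester is reduced at the acid stage with excess iBu2AlH, the carboxyl being shielded as its aluminium salt, to give 2-hydroxy-6-[(2S)-4-hydroxy-3-methylidenebutan-2-yl]-4-methoxy-5-methylbenzoic acid F12. BnBr and K2CO3 in DMF then benzylate only the carboxylate and the phenoxide, leaving the aliphatic hydroxyl free, to give 13.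

**Step 3.** The reaction may stall with this ortho-substituted aldehyde. The fallback sets out from 3 and returns at 5. It is a vinylalumination: methyl propiolate is hydroaluminated with iBu2AlH and N-methylmorpholine N-oxide in THF, and the resulting α-(methoxycarbonyl)vinylaluminium adds to 3 to give 5 directly. No compound outside the route is isolated (F0).

## Further compounds

F1 | step 13 | benzyl 2,4-dihydroxy-5,6-dimethylbenzoate | Cc1c(C)c(C(=O)OCc2ccccc2)c(O)cc1O
F2 | step 13 | 2,4-dihydroxy-5,6-dimethylbenzoic acid | Cc1c(C)c(C(=O)O)c(O)cc1O
F3 | step 13 | benzyl 2-(benzyloxy)-6-[(2S)-4-bromo-3-methylidenebutan-2-yl]-4-methoxy-5-methylbenzoate | COc1cc(OCc2ccccc2)c(C(=O)OCc2ccccc2)c(c1C)[C@H](C)C(=C)CBr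
F4 | step 5 | (2E)-3-(3,5-dimethoxy-2-methylphenyl)prop-2-enoic acid | COc1cc(OC)cc(c1C)/C=C/C(=O)O
F5 | step 5 | (4R)-3-[(2E)-3-(3,5-dimethoxy-2-methylphenyl)prop-2-enoyl]-4-phenyl-1,3-oxazolidin-2-one | COc1cc(OC)cc(c1C)/C=C/C(=O)N1C(=O)OC[C@H]1c1ccccc1
F6 | step 5 | (4R)-3-[(3R)-3-(3,5-dimethoxy-2-methylphenyl)butanoyl]-4-phenyl-1,3-oxazolidin-2-one | COc1cc(OC)cc(c1C)[C@H](C)CC(=O)N1C(=O)OC[C@H]1c1ccccc1
F7 | step 5 | methyl (3R)-3-(3,5-dimethoxy-2-methylphenyl)butanoate | COc1cc(OC)cc(c1C)[C@H](C)CC(=O)OC
F8 | step 5 | methyl (3R)-3-(3,5-dimethoxy-2-methylphenyl)-2-[(dimethylamino)methyl]butanoate (C2 epimers) | COc1cc(OC)cc(c1C)[C@H](C)C(CN(C)C)C(=O)OC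
F9 | step 6 | methyl (3R)-3-(2-bromo-3,5-dimethoxy-6-methylphenyl)-2-methylidenebutanoate | COc1cc(OC)c(Br)c(c1C)[C@H](C)C(=C)C(=O)OC
F10 | step 14 | benzyl 2-(benzyloxy)-6-{(2S)-4-[(2,4-bis(benzyloxy)-5,6-dimethylbenzoyl)oxy]-3-methylidenebutan-2-yl}-4-methoxy-5-methylbenzoate | COc1cc(OCc2ccccc2)c(C(=O)OCc2ccccc2)c(c1C)[C@H](C)C(=C)COC(=O)c1c(OCc2ccccc2)cc(OCc2ccccc2)c(C)c1C
F11 | step 14 | benzyl 2-(benzyloxy)-6-{(2S)-4-[(2,4-bis(benzyloxy)-5,6-dimethylbenzoyl)oxy]-3-oxobutan-2-yl}-4-methoxy-5-methylbenzoate | COc1cc(OCc2ccccc2)c(C(=O)OCc2ccccc2)c(c1C)[C@H](C)C(=O)COC(=O)c1c(OCc2ccccc2)cc(OCc2ccccc2)c(C)c1C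
F12 | step 10 | 2-hydroxy-6-[(2S)-4-hydroxy-3-methylidenebutan-2-yl]-4-methoxy-5-methylbenzoic acid | COc1cc(O)c(C(=O)O)c(c1C)[C@H](C)C(=C)CO
F0 | step 3 | none | none
A1 | alternative 1 | open-chain diketo-dioxinone carrying the silyl-protected C4–C3–C9 chain and the dibenzyl ring B ester (configuration as in the SMILES) | CC1(C)OC(=O)C=C(O1)CC(=O)C(C)C(=O)[C@H](C)[C@@H](O[Si](C)(C)C(C)(C)C)COC(=O)c1c(OCc3ccccc3)cc(OCc3ccccc3)c(C)c1C
A2 | alternative 1 | 7-hydroxy-2,2,6-trimethylbenzodioxin-4-one bearing the C4–C3–C9 chain at position 5 (configuration as in the SMILES) | CC1(C)OC(=O)c2c(O1)cc(O)c(C)c2[C@H](C)[C@@H](O[Si](C)(C)C(C)(C)C)COC(=O)c1c(OCc3ccccc3)cc(OCc3ccccc3)c(C)c1C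
A3 | alternative 2 | [(3S)-7-(benzyloxy)-2-hydroxy-5-methoxy-3,4-dimethyl-1-oxo-2,3-dihydro-1H-inden-2-yl]methyl 2,4-bis(benzyloxy)-5,6-dimethylbenzoate (carbinol centre undefined) | COc1cc(OCc3ccccc3)c2c(c1C)[C@H](C)C(O)(COC(=O)c1c(OCc3ccccc3)cc(OCc3ccccc3)c(C)c1C)C2=O
A4 | alternative 2 | tribenzyl ether of the target lactol | COc1cc(OCc3ccccc3)c2c(c1C)[C@H](C)[C@](O)(COC(=O)c1c(OCc3ccccc3)cc(OCc3ccccc3)c(C)c1C)OC2=O
A5 | alternative 3 | 1,3-dimethoxy-1-(trimethylsilyloxy)penta-1,3-diene | CC=C(OC)C=C(OC)O[Si](C)(C)C
A6 | alternative 3 | tert-butyl ynoate carrying the silyl-protected C4–C3–C9 chain and the dibenzyl ring B ester (configuration as in the SMILES) | CC(C)(C)OC(=O)C#C[C@H](C)[C@H](O[Si](C)(C)C(C)(C)C)COC(=O)c1c(OCc2ccccc2)cc(OCc2ccccc2)c(C)c1C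
A7 | alternative 3 | tert-butyl 2-hydroxy-4-methoxy-5-methylbenzoate carrying the full C4–C3–C9 chain at position 6 (configuration as in the SMILES) | COc1cc(O)c(C(=O)OC(C)(C)C)c(c1C)[C@H](C)[C@H](O[Si](C)(C)C(C)(C)C)COC(=O)c1c(OCc2ccccc2)cc(OCc2ccccc2)c(C)c1C
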